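**Retrosynthetic overview**
1. Target 19 comes from its 5-O-methyl ether 17 by cleaving the one methyl ether that lies peri to the C4 ketone.
2. Ring C of 17 is disconnected at C4–C4a: an aryllithium at C4a, made from a C–Br bond, is acylated by a tethered Weinreb amide (Parham cyclisation of 14). Rings A and B are bought as benzenes, and ring C is the only ring formed, last.
3. The strategy rests on two features. C4a is the ring-A carbon flanked by O1 and O5, so a bromine there gives a regiodefined carbanion. The C2–O1 bond is a 2,4,6-trimethoxybenzylic (ring B) ether that would ionise under Friedel–Crafts acid, so the closure must be anionic and acid-free.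
4. The C2 stereocentre is set before ring closure by enantioselective CuH conjugate reduction of Z-β-aryloxy cinnamate 12, the oxa-Michael adduct of phenol 7 and aryl propiolate 11.
5. Phenol 7 comes from 3,5-dimethoxyphenol by ortho-bromination, O-(1,1-dimethylallyl)ation and Claisen rearrangement; ynoate 11 from 2,4,6-trimethoxybenzaldehyde by Corey–Fuchs homologation.

Key step: step 10

Remark: the hand of the bisphosphine that leads from Z-12 to (3S)-13 cannot be fixed by analogy alone; (S)-DTBM-SEGPHOS is written, and its antipode is used if a test reduction shows the opposite sense.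

**Step 1**
Reactants: 1 3,5-dimethoxyphenol
Product: 2 2-bromo-3,5-dimethoxyphenol
Conditions: NBS (1.0 equiv), i-Pr2NH (10 mol %), CH2Cl2, 0 °C
Reagents that add atoms: N-bromosuccinimide, O=C1CCC(=O)N1Br
Why: Electrophilic aromatic bromination in which the N-bromoamine formed in situ is hydrogen-bonded to the phenol and should deliver bromine to one of the two equivalent ortho carbons in preference to the para carbon; any 4-bromo isomer is removed by chromatography.

**Step 2**
Reactants: 3 2-methylbut-3-en-2-ol
Product: 5 methyl 2-methylbut-3-en-2-yl carbonate, via lithium 2-methylbut-3-en-2-olate 4 (not isolated)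
Conditions: n-BuLi, THF, −78 → 0 °C; ClCO2Me, 0 °C → rt
Reagents that add atoms: methyl chloroformate, COC(=O)Cl
Why: O-Acylation of a tertiary lithium alkoxide by a chloroformate is a standard carbonate synthesis that avoids ionising the tertiary allylic alcohol.

**Step 3**
Reactants: 2 2-bromo-3,5-dimethoxyphenol; 5 methyl 2-methylbut-3-en-2-yl carbonate
Product: 6 2-bromo-1,5-dimethoxy-3-[(2-methylbut-3-en-2-yl)oxy]benzene
Conditions: Pd(PPh3)4 (3 mol %), 4 Å MS, THF, 0 °C → rt
Reagents that add atoms: none
Why: Tsuji–Trost O-allylation, in which Pd(0) ionises the carbonate with loss of CO2, the methoxide released deprotonates the phenol, and the phenoxide attacks the more substituted terminus of the 1,1-dimethylallyl–palladium complex under kinetic control, while the electron-rich aryl bromide should not undergo oxidative addition at this temperature.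

**Step 4**
Reactants: 6 2-bromo-1,5-dimethoxy-3-[(2-methylbut-3-en-2-yl)oxy]benzene
Product: 7 2-bromo-3,5-dimethoxy-6-(3-methylbut-2-en-1-yl)phenol
Conditions: PhNEt2, 130 °C
Reagents that add atoms: none
Why: Aromatic Claisen rearrangement, whose [3,3] shift can end only at the one free ortho carbon (the other carries bromine), converts the 1,1-dimethylallyl ether into a normal prenyl group, and is followed by tautomerisation of the dienone to the phenol.

**Step 5**
Reactants: 8 2,4,6-trimethoxybenzaldehyde
Product: 9 2-(2,2-dibromoethenyl)-1,3,5-trimethoxybenzene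
Conditions: CBr4, PPh3, CH2Cl2, 0 °C
Reagents that add atoms: carbon tetrabromide, BrC(Br)(Br)Br
Why: First stage of the Corey–Fuchs homologation, a Wittig-type olefination by dibromomethylenetriphenylphosphorane that tolerates electron-rich, ortho-substituted benzaldehydes.

**Step 6**
Reactants: 9 2-(2,2-dibromoethenyl)-1,3,5-trimethoxybenzene
Product: 11 methyl 3-(2,4,6-trimethoxyphenyl)prop-2-ynoate, via lithium (2,4,6-trimethoxyphenyl)acetylide 10 (not isolated)
Conditions: n-BuLi (2.1 equiv), THF, −78 °C; ClCO2Me, −78 → 0 °C
Reagents that add atoms: methyl chloroformate, COC(=O)Cl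
Why: Second stage of the Corey–Fuchs sequence, in which elimination and bromine–lithium exchange give the lithium acetylide, which is C-acylated by the chloroformate in the same flask.

**Step 7**
Reactants: 7 2-bromo-3,5-dimethoxy-6-(3-methylbut-2-en-1-yl)phenol; 11 methyl 3-(2,4,6-trimethoxyphenyl)prop-2-ynoate
Product: 12 methyl (2Z)-3-[2-bromo-3,5-dimethoxy-6-(3-methylbut-2-en-1-yl)phenoxy]-3-(2,4,6-trimethoxyphenyl)prop-2-enoate
Conditions: Cs2CO3 (0.3 equiv), DMF, 80 °C
Reagents that add atoms: none
Why: Base-catalysed oxa-Michael addition of the phenoxide to the β-carbon of the aryl propiolate, a known route to β-aryloxy cinnamates; anti addition should give the Z alkene, and any E isomer is separated because it would lead to the other enantiomer in step 8.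

**Step 8**
Reactants: 12 methyl (2Z)-3-[2-bromo-3,5-dimethoxy-6-(3-methylbut-2-en-1-yl)phenoxy]-3-(2,4,6-trimethoxyphenyl)prop-2-enoate
Product: 13 methyl (3S)-3-[2-bromo-3,5-dimethoxy-6-(3-methylbut-2-en-1-yl)phenoxy]-3-(2,4,6-trimethoxyphenyl)propanoate
Conditions: Cu(OAc)2 (5 mol %), (S)-DTBM-SEGPHOS (5.5 mol %), (EtO)2MeSiH, t-BuOH, toluene, 0 °C → rt
Reagents that add atoms: none
Why: Proposed new method: the ligated copper hydride should add hydride to the β-carbon of the vinylogous carbonate from the alkene face left open by the bisphosphine, giving a copper enolate that t-BuOH protonates at the α-carbon faster than it can expel the β-aryloxy group while the silane regenerates Cu–H; the closest known reaction type is the asymmetric CuH conjugate reduction of β,β-disubstituted enoates and of chromones; the new stereocentre (C3 here, C2 of the flavanone) is set by this ligand-controlled facial delivery to the single Z alkene, and the aryl bromide and the prenyl alkene are not substrates for CuH.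

**Step 9**
Reactants: 13 methyl (3S)-3-[2-bromo-3,5-dimethoxy-6-(3-methylbut-2-en-1-yl)phenoxy]-3-(2,4,6-trimethoxyphenyl)propanoate
Product: 14 (3S)-3-[2-bromo-3,5-dimethoxy-6-(3-methylbut-2-en-1-yl)phenoxy]-N-methoxy-N-methyl-3-(2,4,6-trimethoxyphenyl)propanamide
Conditions: MeNHOMe·HCl, i-PrMgCl, THF, −20 → 0 °C
Reagents that add atoms: N,O-dimethylhydroxylamine hydrochloride, CNOC.Cl
Why: Weinreb amidation of an unhindered ester by the chloromagnesium amide of MeNHOMe is fast at −20 °C, where the reagent should be too weakly basic to enolise the ester and expel the β-aryloxy group, and it uses no Lewis acid that could ionise the benzylic ether.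

**Step 10**
Reactants: 14 (3S)-3-[2-bromo-3,5-dimethoxy-6-(3-methylbut-2-en-1-yl)phenoxy]-N-methoxy-N-methyl-3-(2,4,6-trimethoxyphenyl)propanamide
Product: 17 (2S)-5,7-dimethoxy-8-(3-methylbut-2-en-1-yl)-2-(2,4,6-trimethoxyphenyl)-2,3-dihydro-4H-chromen-4-one, via C4a aryllithium 15 (not isolated), via lithium hemiaminal alkoxide 16 (not isolated)
Conditions: t-BuLi (2.1 equiv), THF, −100 → −78 °C; AcOH, −78 °C
Reagents that add atoms: none
Why: t-BuLi exchanges the bromine at the future C4a faster than it can deprotonate the α-CH2 or the benzylic CH or add to the amide, the second equivalent destroys t-BuBr, and aryllithium 15, held between the two ring-A oxygens, attacks the tethered N-methoxy-N-methylamide carbonyl to form C4–C4a. The closest known reaction type is the Parham cyclisation of 2-bromoaryl ethers of β-hydroxy Weinreb amides to chroman-4-ones. Ring C (C4a–C4–C3–C2–O1–C8a) closes 6-exo-trig, with the carbonyl oxygen outside the ring. No stereocentre is created in the product: C4 of adduct 16 is transient, and C2 keeps its S configuration because no bond to it is made or broken. The step needs chemoselectivity (exchange and cyclisation before proton transfer, no second addition), which should be secured by the rate of Br–Li exchange at −100 °C, by the intramolecular acylation, and by the N,O-chelated lithium adduct 16, which holds until the cold AcOH quench so that the β-aryloxy ketone never meets base. The acid-free conditions leave the ionisable C2–O1 bond and the prenyl group untouched.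

**Step 11**
Reactants: 17 (2S)-5,7-dimethoxy-8-(3-methylbut-2-en-1-yl)-2-(2,4,6-trimethoxyphenyl)-2,3-dihydro-4H-chromen-4-one
Product: 19 (2S)-5-hydroxy-7-methoxy-8-(3-methylbut-2-en-1-yl)-2-(2,4,6-trimethoxyphenyl)-2,3-dihydro-4H-chromen-4-one (CNP0307910.1), via 5-O-dichloroboryl chelate 18 (not isolated)
Conditions: BCl3 (1.5 equiv), CH2Cl2, −78 → −40 °C; cold aq NaHCO3
Reagents that add atoms: none
Why: Chelation-directed Lewis-acid ether cleavage, in which boron binds the C4 carbonyl and the peri 5-methoxy oxygen in a six-membered chelate so that chloride removes only that methyl group, while the low temperature and the cold bicarbonate quench are meant to keep the C2–O1 benzylic ether from ionising and the prenyl group from adding HCl.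

**Compound list**
1 | 3,5-dimethoxyphenol | COc1cc(O)cc(OC)c1 | starting material
2 | 2-bromo-3,5-dimethoxyphenol | Oc1cc(OC)cc(OC)c1Br | intermediate
3 | 2-methylbut-3-en-2-ol | C=CC(C)(C)O | starting material
4 | lithium 2-methylbut-3-en-2-olate | [Li]OC(C)(C)C=C | intermediate
5 | methyl 2-methylbut-3-en-2-yl carbonate | C=CC(C)(C)OC(=O)OC | intermediate
6 | 2-bromo-1,5-dimethoxy-3-[(2-methylbut-3-en-2-yl)oxy]benzene | C=CC(C)(C)Oc1cc(OC)cc(OC)c1Br | intermediate
7 | 2-bromo-3,5-dimethoxy-6-(3-methylbut-2-en-1-yl)phenol | Oc1c(Br)c(OC)cc(OC)c1CC=C(C)C | intermediate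
8 | 2,4,6-trimethoxybenzaldehyde | COc1cc(OC)c(C=O)c(OC)c1 | starting material
9 | 2-(2,2-dibromoethenyl)-1,3,5-trimethoxybenzene | COc1cc(OC)c(C=C(Br)Br)c(OC)c1 | intermediate
10 | lithium (2,4,6-trimethoxyphenyl)acetylide | [Li]C#Cc1c(OC)cc(OC)cc1OC | intermediate
11 | methyl 3-(2,4,6-trimethoxyphenyl)prop-2-ynoate | COC(=O)C#Cc1c(OC)cc(OC)cc1OC | intermediate
12 | methyl (2Z)-3-[2-bromo-3,5-dimethoxy-6-(3-methylbut-2-en-1-yl)phenoxy]-3-(2,4,6-trimethoxyphenyl)prop-2-enoate | COC(=O)/C=C(/c1c(OC)cc(OC)cc1OC)Oc1c(Br)c(OC)cc(OC)c1CC=C(C)C | intermediate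
13 | methyl (3S)-3-[2-bromo-3,5-dimethoxy-6-(3-methylbut-2-en-1-yl)phenoxy]-3-(2,4,6-trimethoxyphenyl)propanoate | COC(=O)C[C@H](Oc1c(Br)c(OC)cc(OC)c1CC=C(C)C)c1c(OC)cc(OC)cc1OC | intermediate
14 | (3S)-3-[2-bromo-3,5-dimethoxy-6-(3-methylbut-2-en-1-yl)phenoxy]-N-methoxy-N-methyl-3-(2,4,6-trimethoxyphenyl)propanamide | CON(C)C(=O)C[C@H](Oc1c(Br)c(OC)cc(OC)c1CC=C(C)C)c1c(OC)cc(OC)cc1OC | intermediate
15 | (3S)-3-[2-lithio-3,5-dimethoxy-6-(3-methylbut-2-en-1-yl)phenoxy]-N-methoxy-N-methyl-3-(2,4,6-trimethoxyphenyl)propanamide | CON(C)C(=O)C[C@H](Oc1c([Li])c(OC)cc(OC)c1CC=C(C)C)c1c(OC)cc(OC)cc1OC | intermediate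
16 | lithium (2S)-5,7-dimethoxy-4-[methoxy(methyl)amino]-8-(3-methylbut-2-en-1-yl)-2-(2,4,6-trimethoxyphenyl)chroman-4-olate (C4 configuration undefined) | COc1cc(OC)c([C@@H]2CC(O[Li])(N(C)OC)c3c(OC)cc(OC)c(CC=C(C)C)c3O2)c(OC)c1 | intermediate
17 | (2S)-5,7-dimethoxy-8-(3-methylbut-2-en-1-yl)-2-(2,4,6-trimethoxyphenyl)-2,3-dihydro-4H-chromen-4-one | COc1cc(OC)c([C@@H]2CC(=O)c3c(OC)cc(OC)c(CC=C(C)C)c3O2)c(OC)c1 | intermediate
18 | (2S)-5-(dichloroboryloxy)-7-methoxy-8-(3-methylbut-2-en-1-yl)-2-(2,4,6-trimethoxyphenyl)-2,3-dihydro-4H-chromen-4-one (boron chelated to the C4 carbonyl) | COc1cc(OC)c([C@@H]2CC(=O)c3c(OB(Cl)Cl)cc(OC)c(CC=C(C)C)c3O2)c(OC)c1 | intermediate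
19 | (2S)-5-hydroxy-7-methoxy-8-(3-methylbut-2-en-1-yl)-2-(2,4,6-trimethoxyphenyl)-2,3-dihydro-4H-chromen-4-one | COc1cc(OC)c([C@@H]2CC(=O)c3c(O)cc(OC)c(CC=C(C)C)c3O2)c(OC)c1 | target

**Step count**
Total: 11 steps. Longest linear sequence: 8 steps (steps 1, 3, 4, 7, 8, 9, 10, 11).

**Steps most likely to fail**

Step 8 (proposed new method). Hydride transfer to the congested, donor-deactivated β-carbon may be too slow. The copper enolate may expel the β-aryloxy group before it is protonated, which would release the phenol and over-reduce the cinnamate. Facial discrimination between a twisted aryl group and an aryloxy group may be poor. The fallback uses known chemistry, sets out from ynoate 11 and phenol 7, and comes back to the route at ester 13. Gold(I)-catalysed hydration of 11 (Ph3PAuCl/AgOTf, aqueous dioxane) would give methyl 3-oxo-3-(2,4,6-trimethoxyphenyl)propanoate F1. Noyori hydrogenation with Ru–(S)-BINAP and H2 in MeOH would give methyl (3R)-3-hydroxy-3-(2,4,6-trimethoxyphenyl)propanoate F2, the ligand hand being chosen by analogy with aroylacetates. Mitsunobu etherification of F2 with 7 (PPh3, DIAD, toluene, −20 °C) should then give 13 with inversion. It is the second choice because the activated 2,4,6-trimethoxybenzylic oxyphosphonium ion may ionise, which would erode enantiomeric purity and favour elimination.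

Step 10 (key step). Proton transfer from the α-CH2 to the aryllithium may compete with cyclisation, and the resulting amide enolate would expel the phenoxide; t-BuLi may also add to the amide before exchange is complete. The fallback sets out from ester 13 and comes back at ketone 17. Saponification (LiOH, THF/H2O, 0 °C) would give (3S)-3-[2-bromo-3,5-dimethoxy-6-(3-methylbut-2-en-1-yl)phenoxy]-3-(2,4,6-trimethoxyphenyl)propanoic acid F3. Treatment of F3 with n-BuLi (1 equiv) and then t-BuLi (2 equiv) at −100 °C, with warming to −40 °C, lets the aryllithium add to the lithium carboxylate in the original Parham manner. The α-protons of the carboxylate are not acidic enough for E1cB loss of the phenoxide, and the dilithium gem-diolate gives 17 only on aqueous quench.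

Step 7. Addition may stall because the two ortho methoxy groups shield and deactivate the alkyne β-carbon and the phenoxide is 2,6-disubstituted, and prolonged heating may scramble the alkene geometry. The fallback sets out from ynoate 11 and phenol 7 and comes back at acrylate 12. Anti hydroiodination of 11 (NaI, AcOH, 70 °C) would give methyl (2Z)-3-iodo-3-(2,4,6-trimethoxyphenyl)prop-2-enoate F4. Copper-catalysed vinyl C–O coupling of F4 with 7 (CuI, N,N-dimethylglycine, Cs2CO3, dioxane, 90 °C) should then give 12 with retention of geometry; the vinyl iodide is far more reactive than the hindered aryl bromide of 7.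

**Further compounds**
F1 | step 8 | methyl 3-oxo-3-(2,4,6-trimethoxyphenyl)propanoate | COC(=O)CC(=O)c1c(OC)cc(OC)cc1OC
F2 | step 8 | methyl (3R)-3-hydroxy-3-(2,4,6-trimethoxyphenyl)propanoate | COC(=O)C[C@@H](O)c1c(OC)cc(OC)cc1OC
F3 | step 10 | (3S)-3-[2-bromo-3,5-dimethoxy-6-(3-methylbut-2-en-1-yl)phenoxy]-3-(2,4,6-trimethoxyphenyl)propanoic acid | OC(=O)C[C@H](Oc1c(Br)c(OC)cc(OC)c1CC=C(C)C)c1c(OC)cc(OC)cc1OC
F4 | step 7 | methyl (2Z)-3-iodo-3-(2,4,6-trimethoxyphenyl)prop-2-enoate | COC(=O)/C=C(\I)c1c(OC)cc(OC)cc1OC
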